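**Retrosynthetic overview**

1. Feature: the rings are lettered A–J from the 2,4,6-trihydroxyphenyl end, and C1 of each ring is the carbon bonded to the ether oxygen coming from the preceding ring. In rings C, E, G, I and J the middle pyrogallol oxygen sits on C4, para to C1; in rings B, D, F and H the onward ether oxygen is also on C4. Every ring B–J can therefore enter as a 4-fluorobenzaldehyde whose CHO on C4 activates C1–F and is later replaced by oxygen.
2. Target 25 ⇐ BBr3 cleavage of 21 methyl ethers ⇐ pentaphenol 24 ⇐ five-fold Baeyer–Villiger (Dakin) oxidation of penta-aldehyde 22, forming C4–O on rings C, E, G, I and J.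
3. 22 ⇐ SNAr of the AB phenol 7 on octamer fluoride 21. 21 ⇐ dimer fluoride 15 (rings I–J), extended three times by SNAr with dimer phenol 14 followed by dioxolane hydrolysis (dioxolane = fluoride switched off, CHO = switched on).
4. 14 and 15 ⇐ one common dimer 12 ⇐ phenol 11 + aldehyde 4. 11 ⇐ 4 by acetalisation and ortho-lithiation/borylation/oxidation. 7 ⇐ 1 and 4 by Dakin, SNAr, Dakin.
5. No ring is formed in the route. All ten benzene rings come from aldehydes 1 and 4 and are joined in the order A–B; dimer 12; I–J with G–H; then E–F; then C–D; then A–B.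

Key step: step 16

Remark: the target has no stereocentre, and 4-fluoro-2,6-dimethoxybenzaldehyde (4) is taken as a purchasable building block.

**Route**

Step 1
Reactants: 1 2,4,6-trimethoxybenzaldehyde
Product: 3 2,4,6-trimethoxyphenol, via 2,4,6-trimethoxyphenyl formate 2 (not isolated)
Conditions: mCPBA, CH2Cl2, 0 °C to rt; then K2CO3 (cat.), MeOH, rt
Reagents that add atoms: mCPBA (3-chloroperoxybenzoic acid), OOC(=O)c1cccc(Cl)c1
Why: Baeyer–Villiger (Dakin-type) oxidation, in which the trimethoxyphenyl group migrates in preference to hydride and the resulting formate is cleaved by methanolysis.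

Step 2
Reactants: 3 2,4,6-trimethoxyphenol; 4 4-fluoro-2,6-dimethoxybenzaldehyde
Product: 5 2,6-dimethoxy-4-(2,4,6-trimethoxyphenoxy)benzaldehyde (rings A–B)
Conditions: Cs2CO3, DMSO, 90 °C, Ar
Reagents that add atoms: none
Why: Nucleophilic aromatic substitution (SNAr), the caesium phenoxide displacing the only fluoride, which lies para to the formyl group.

Step 3
Reactants: 5 2,6-dimethoxy-4-(2,4,6-trimethoxyphenoxy)benzaldehyde
Product: 7 2,6-dimethoxy-4-(2,4,6-trimethoxyphenoxy)phenol, via aryl formate 6 (not isolated)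
Conditions: mCPBA, CH2Cl2, 0 °C to rt; then K2CO3 (cat.), MeOH, rt
Reagents that add atoms: mCPBA (3-chloroperoxybenzoic acid), OOC(=O)c1cccc(Cl)c1
Why: Baeyer–Villiger (Dakin-type) oxidation of a 2,6-dimethoxy-4-aryloxybenzaldehyde, the electron-rich aryl group migrating to oxygen before methanolysis of the formate.

Step 4
Reactants: 4 4-fluoro-2,6-dimethoxybenzaldehyde
Product: 8 2-(4-fluoro-2,6-dimethoxyphenyl)-1,3-dioxolane
Conditions: ethylene glycol, p-TsOH (cat.), toluene, reflux, Dean–Stark; Et3N quench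
Reagents that add atoms: ethylene glycol, OCCO
Why: Acid-catalysed acetalisation driven by azeotropic removal of water, which turns the formyl group into a base-stable dioxolane that does not activate the fluoride.

Step 5
Reactants: 8 2-(4-fluoro-2,6-dimethoxyphenyl)-1,3-dioxolane
Product: 11 3-(1,3-dioxolan-2-yl)-6-fluoro-2,4-dimethoxyphenol, via aryllithium 9 (not isolated), via lithium aryltrimethoxyborate 10 (not isolated)
Conditions: n-BuLi, THF, −78 °C; B(OMe)3, −78 to 0 °C; then H2O2, aq NaOH, 0 °C to rt; NH4Cl work-up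
Reagents that add atoms: hydrogen peroxide, OO
Why: Directed ortho-metalation at the only kind of ring C–H (between F and OMe, both of which acidify it), followed by borylation and oxidative aryl shift from boron to oxygen; −78 °C is held to prevent loss of LiF to an aryne.

Step 6
Reactants: 11 3-(1,3-dioxolan-2-yl)-6-fluoro-2,4-dimethoxyphenol; 4 4-fluoro-2,6-dimethoxybenzaldehyde
Product: 12 4-[3-(1,3-dioxolan-2-yl)-6-fluoro-2,4-dimethoxyphenoxy]-2,6-dimethoxybenzaldehyde
Conditions: Cs2CO3, DMSO, 100 °C, Ar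
Reagents that add atoms: none
Why: SNAr at the formyl-activated fluoride of 4; the fluoride of 11 carries only a dioxolane para and a phenoxide ortho, so it should not be displaced and no self-condensation is expected.

Step 7
Reactants: 12 4-[3-(1,3-dioxolan-2-yl)-6-fluoro-2,4-dimethoxyphenoxy]-2,6-dimethoxybenzaldehyde
Product: 14 4-[3-(1,3-dioxolan-2-yl)-6-fluoro-2,4-dimethoxyphenoxy]-2,6-dimethoxyphenol, via dimer formate 13 (not isolated)
Conditions: mCPBA, CH2Cl2/aq NaHCO3 (two-phase), 0 °C to rt; then K2CO3 (cat.), MeOH, rt; pH 7 work-up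
Reagents that add atoms: mCPBA (3-chloroperoxybenzoic acid), OOC(=O)c1cccc(Cl)c1
Why: Baeyer–Villiger (Dakin-type) oxidation of the one free formyl group, the bicarbonate phase keeping the acid-labile dioxolane of the other ring intact.

Step 8
Reactants: 12 4-[3-(1,3-dioxolan-2-yl)-6-fluoro-2,4-dimethoxyphenoxy]-2,6-dimethoxybenzaldehyde
Product: 15 4-fluoro-3-(4-formyl-3,5-dimethoxyphenoxy)-2,6-dimethoxybenzaldehyde (rings I–J)
Conditions: 1 M aq HCl, THF, rt
Reagents that add atoms: water, O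
Why: Acid-catalysed acetal hydrolysis, fast for an acetal of an electron-rich benzaldehyde, which restores the formyl group para to the fluoride and so switches that fluoride on.

Step 9
Reactants: 14 4-[3-(1,3-dioxolan-2-yl)-6-fluoro-2,4-dimethoxyphenoxy]-2,6-dimethoxyphenol; 15 4-fluoro-3-(4-formyl-3,5-dimethoxyphenoxy)-2,6-dimethoxybenzaldehyde
Product: 16 tetramer G–H–I–J (ring G: C1–F, C4 dioxolane; rings I and J: C4–CHO)
Conditions: Cs2CO3, DMSO, 100 °C, Ar
Reagents that add atoms: none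
Why: SNAr of the 2,6-dimethoxyphenoxide of 14 on the only formyl-activated fluoride (ring I of 15); the fluoride that 14 brings in is para to a dioxolane and stays inert.

Step 10
Reactants: 16 tetramer G–H–I–J with dioxolane on ring G
Product: 17 tetramer G–H–I–J trialdehyde (ring G: C1–F, C4–CHO)
Conditions: 1 M aq HCl, THF, rt
Reagents that add atoms: water, O
Why: Acid-catalysed acetal hydrolysis; the diaryl ethers, methyl ethers and aldehydes are untouched, and the ring G fluoride becomes activated.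

Step 11
Reactants: 14 dimer phenol (as above); 17 tetramer trialdehyde fluoride
Product: 18 hexamer E–F–G–H–I–J (ring E: C1–F, C4 dioxolane; rings G, I, J: C4–CHO)
Conditions: Cs2CO3, DMSO, 100 °C, Ar
Reagents that add atoms: none
Why: SNAr at the single formyl-activated fluoride (ring G), the same reaction as step 9 on the next homologue.

Step 12
Reactants: 18 hexamer with dioxolane on ring E
Product: 19 hexamer tetra-aldehyde (ring E: C1–F, C4–CHO)
Conditions: 1 M aq HCl, THF, rt
Reagents that add atoms: water, O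
Why: Acid-catalysed acetal hydrolysis, as in step 10.

Step 13
Reactants: 14 dimer phenol (as above); 19 hexamer tetra-aldehyde fluoride
Product: 20 octamer C–D–E–F–G–H–I–J (ring C: C1–F, C4 dioxolane; rings E, G, I, J: C4–CHO)
Conditions: Cs2CO3, DMSO, 100 °C, Ar
Reagents that add atoms: none
Why: SNAr at the single formyl-activated fluoride (ring E), as in steps 9 and 11.

Step 14
Reactants: 20 octamer with dioxolane on ring C
Product: 21 octamer penta-aldehyde (ring C: C1–F, C4–CHO)
Conditions: 1 M aq HCl, THF, rt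
Reagents that add atoms: water, O
Why: Acid-catalysed acetal hydrolysis, as in step 10.

Step 15
Reactants: 7 2,6-dimethoxy-4-(2,4,6-trimethoxyphenoxy)phenol; 21 octamer penta-aldehyde fluoride
Product: 22 permethylated decamer penta-aldehyde (CHO on C4 of rings C, E, G, I, J)
Conditions: Cs2CO3, DMSO, 100 °C, Ar
Reagents that add atoms: none
Why: SNAr of the phenoxide of 7 on the one fluoride of 21, which is para to the ring C formyl group; this forms the B–O–C link and completes the chain.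

Step 16
Reactants: 22 permethylated decamer penta-aldehyde
Product: 24 decamer pentaphenol with twenty-one methyl ethers, via decamer pentaformate 23 (not isolated)
Conditions: mCPBA (excess), CH2Cl2, 0 °C to rt; aq Na2S2O3/NaHCO3 wash; then K2CO3 (cat.), degassed MeOH, rt, Ar; AcOH quench
Reagents that add atoms: mCPBA (3-chloroperoxybenzoic acid), OOC(=O)c1cccc(Cl)c1
Why: The peracid adds to each formyl group to give a Criegee adduct, from which the aryl group migrates from carbon to oxygen with loss of 3-chlorobenzoate; the five aryl formates of 23 are then cleaved by methanolysis. This is a Baeyer–Villiger oxidation of aryl aldehydes (Dakin-type), the reaction already run in steps 1, 3 and 7 on 2,6-dimethoxybenzaldehydes. No ring closes and no stereocentre is created; the five new bonds are the C4–O bonds of rings C, E, G, I and J. The step needs aryl rather than hydride migration at all five sites, and the two methoxy groups flanking every formyl-bearing carbon together with the para aryloxy group should make the aryl group the better migrating group each time. It also needs attack at the aldehydes rather than at the electron-rich rings, which the limited peracid excess at low temperature should secure, the nine diaryl ether links and the methyl ethers being inert. The phenols are set free only in the degassed methanolysis and so are never exposed to the oxidant.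

Step 17
Reactants: 24 decamer pentaphenol with twenty-one methyl ethers
Product: 25 CNP0255890.0 (target, twenty-six free hydroxyls)
Conditions: BBr3 (excess), CH2Cl2, −78 °C to rt, Ar; then H2O, 0 °C
Reagents that add atoms: none
Why: Lewis acid-mediated aryl methyl ether cleavage, in which BBr3 coordinates each methoxy oxygen and bromide attacks the methyl carbon; the diaryl ether oxygens carry no sp3 carbon and survive, and water hydrolyses the aryl borates to the phenols.

**Compound list**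

1 | 2,4,6-trimethoxybenzaldehyde | COc1cc(OC)c(C=O)c(OC)c1 | starting material
2 | 2,4,6-trimethoxyphenyl formate | COc1cc(OC)c(OC=O)c(OC)c1 | intermediate
3 | 2,4,6-trimethoxyphenol (ring A) | COc1cc(OC)c(O)c(OC)c1 | intermediate
4 | 4-fluoro-2,6-dimethoxybenzaldehyde | COc1cc(F)cc(OC)c1C=O | starting material
5 | 2,6-dimethoxy-4-(2,4,6-trimethoxyphenoxy)benzaldehyde | COc1cc(OC)c(Oc2cc(OC)c(C=O)c(OC)c2)c(OC)c1 | intermediate
6 | 2,6-dimethoxy-4-(2,4,6-trimethoxyphenoxy)phenyl formate | COc1cc(OC)c(Oc2cc(OC)c(OC=O)c(OC)c2)c(OC)c1 | intermediate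
7 | 2,6-dimethoxy-4-(2,4,6-trimethoxyphenoxy)phenol (rings A–B) | COc1cc(OC)c(Oc2cc(OC)c(O)c(OC)c2)c(OC)c1 | intermediate
8 | 2-(4-fluoro-2,6-dimethoxyphenyl)-1,3-dioxolane | COc1cc(F)cc(OC)c1C1OCCO1 | intermediate
9 | [3-(1,3-dioxolan-2-yl)-6-fluoro-2,4-dimethoxyphenyl]lithium | [Li]c1c(F)cc(OC)c(C2OCCO2)c1OC | intermediate
10 | lithium [3-(1,3-dioxolan-2-yl)-6-fluoro-2,4-dimethoxyphenyl]trimethoxyborate | [Li+].CO[B-](OC)(OC)c1c(F)cc(OC)c(C2OCCO2)c1OC | intermediate
11 | 3-(1,3-dioxolan-2-yl)-6-fluoro-2,4-dimethoxyphenol | Oc1c(F)cc(OC)c(C2OCCO2)c1OC | intermediate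
12 | 4-[3-(1,3-dioxolan-2-yl)-6-fluoro-2,4-dimethoxyphenoxy]-2,6-dimethoxybenzaldehyde | Fc1cc(OC)c(C2OCCO2)c(OC)c1Oc1cc(OC)c(C=O)c(OC)c1 | intermediate
13 | 4-[3-(1,3-dioxolan-2-yl)-6-fluoro-2,4-dimethoxyphenoxy]-2,6-dimethoxyphenyl formate | Fc1cc(OC)c(C2OCCO2)c(OC)c1Oc1cc(OC)c(OC=O)c(OC)c1 | intermediate
14 | 4-[3-(1,3-dioxolan-2-yl)-6-fluoro-2,4-dimethoxyphenoxy]-2,6-dimethoxyphenol | Fc1cc(OC)c(C2OCCO2)c(OC)c1Oc1cc(OC)c(O)c(OC)c1 | intermediate
15 | 4-fluoro-3-(4-formyl-3,5-dimethoxyphenoxy)-2,6-dimethoxybenzaldehyde (rings I–J) | Fc1cc(OC)c(C=O)c(OC)c1Oc1cc(OC)c(C=O)c(OC)c1 | intermediate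
16 | tetramer G–H–I–J; ring G has C1–F and a C4 1,3-dioxolan-2-yl group, rings I and J have C4–CHO | Fc1cc(OC)c(C2OCCO2)c(OC)c1Oc1cc(OC)c(Oc2cc(OC)c(C=O)c(OC)c2Oc2cc(OC)c(C=O)c(OC)c2)c(OC)c1 | intermediate
17 | tetramer G–H–I–J trialdehyde; ring G has C1–F and C4–CHO | Fc1cc(OC)c(C=O)c(OC)c1Oc1cc(OC)c(Oc2cc(OC)c(C=O)c(OC)c2Oc2cc(OC)c(C=O)c(OC)c2)c(OC)c1 | intermediate
18 | hexamer E–J; ring E has C1–F and a C4 1,3-dioxolan-2-yl group, rings G, I and J have C4–CHO | Fc1cc(OC)c(C2OCCO2)c(OC)c1Oc1cc(OC)c(Oc2cc(OC)c(C=O)c(OC)c2Oc2cc(OC)c(Oc3cc(OC)c(C=O)c(OC)c3Oc3cc(OC)c(C=O)c(OC)c3)c(OC)c2)c(OC)c1 | intermediate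
19 | hexamer E–J tetra-aldehyde; ring E has C1–F and C4–CHO | Fc1cc(OC)c(C=O)c(OC)c1Oc1cc(OC)c(Oc2cc(OC)c(C=O)c(OC)c2Oc2cc(OC)c(Oc3cc(OC)c(C=O)c(OC)c3Oc3cc(OC)c(C=O)c(OC)c3)c(OC)c2)c(OC)c1 | intermediate
20 | octamer C–J; ring C has C1–F and a C4 1,3-dioxolan-2-yl group, rings E, G, I and J have C4–CHO | Fc1cc(OC)c(C2OCCO2)c(OC)c1Oc1cc(OC)c(Oc2cc(OC)c(C=O)c(OC)c2Oc2cc(OC)c(Oc3cc(OC)c(C=O)c(OC)c3Oc3cc(OC)c(Oc4cc(OC)c(C=O)c(OC)c4Oc4cc(OC)c(C=O)c(OC)c4)c(OC)c3)c(OC)c2)c(OC)c1 | intermediate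
21 | octamer C–J penta-aldehyde; ring C has C1–F and C4–CHO | Fc1cc(OC)c(C=O)c(OC)c1Oc1cc(OC)c(Oc2cc(OC)c(C=O)c(OC)c2Oc2cc(OC)c(Oc3cc(OC)c(C=O)c(OC)c3Oc3cc(OC)c(Oc4cc(OC)c(C=O)c(OC)c4Oc4cc(OC)c(C=O)c(OC)c4)c(OC)c3)c(OC)c2)c(OC)c1 | intermediate
22 | permethylated decamer A–J penta-aldehyde; CHO on C4 of rings C, E, G, I and J | COc1cc(OC)c(Oc2cc(OC)c(Oc3cc(OC)c(C=O)c(OC)c3Oc3cc(OC)c(Oc4cc(OC)c(C=O)c(OC)c4Oc4cc(OC)c(Oc5cc(OC)c(C=O)c(OC)c5Oc5cc(OC)c(Oc6cc(OC)c(C=O)c(OC)c6Oc6cc(OC)c(C=O)c(OC)c6)c(OC)c5)c(OC)c4)c(OC)c3)c(OC)c2)c(OC)c1 | intermediate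
23 | decamer pentaformate; OCHO on C4 of rings C, E, G, I and J | COc1cc(OC)c(Oc2cc(OC)c(Oc3cc(OC)c(OC=O)c(OC)c3Oc3cc(OC)c(Oc4cc(OC)c(OC=O)c(OC)c4Oc4cc(OC)c(Oc5cc(OC)c(OC=O)c(OC)c5Oc5cc(OC)c(Oc6cc(OC)c(OC=O)c(OC)c6Oc6cc(OC)c(OC=O)c(OC)c6)c(OC)c5)c(OC)c4)c(OC)c3)c(OC)c2)c(OC)c1 | intermediate
24 | decamer pentaphenol with twenty-one methyl ethers; OH on C4 of rings C, E, G, I and J | COc1cc(OC)c(Oc2cc(OC)c(Oc3cc(OC)c(O)c(OC)c3Oc3cc(OC)c(Oc4cc(OC)c(O)c(OC)c4Oc4cc(OC)c(Oc5cc(OC)c(O)c(OC)c5Oc5cc(OC)c(Oc6cc(OC)c(O)c(OC)c6Oc6cc(OC)c(O)c(OC)c6)c(OC)c5)c(OC)c4)c(OC)c3)c(OC)c2)c(OC)c1 | intermediate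
25 | CNP0255890.0, the fully deprotected ten-ring phlorotannin | Oc1cc(O)c(Oc2cc(O)c(Oc3cc(O)c(O)c(O)c3Oc3cc(O)c(Oc4cc(O)c(O)c(O)c4Oc4cc(O)c(Oc5cc(O)c(O)c(O)c5Oc5cc(O)c(Oc6cc(O)c(O)c(O)c6Oc6cc(O)c(O)c(O)c6)c(O)c5)c(O)c4)c(O)c3)c(O)c2)c(O)c1 | target

**Step count and risk**

Total step count: 17. Longest linear sequence: 13 steps from 4 (steps 4, 5, 6, 7 or 8, then 9 to 17). Compound 4 is used in steps 2, 4 and 6, compound 12 is divided between steps 7 and 8, and compound 14 is used in steps 9, 11 and 13.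

Steps most likely to fail:

Step 16. Aryl migration may not win cleanly at all five hindered formyl groups, so that hydride migration gives carboxylic acids and the product is a mixture of partly oxidised chains. The fallback sets out from 22. MeMgBr in THF at 0 °C should add to the five aldehydes to give the penta(1-hydroxyethyl) decamer F1 as a mixture of diastereomers. Dess–Martin periodinane in CH2Cl2 should oxidise it to the penta-acetyl decamer F2. Baeyer–Villiger oxidation of these aryl methyl ketones with mCPBA in CH2Cl2 offers only aryl or methyl migration, and the electron-rich aryl groups should migrate to give the decamer penta-acetate F3. K2CO3 in degassed MeOH should then cleave the acetates, and the route is rejoined at 24.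

Step 17. Cleavage of twenty-one methyl ethers may stall at partly methylated stages, and the liberated polyphenol may be lost through air oxidation and irreversible adsorption during isolation. The fallback sets out from 24. The crude product of the BBr3 treatment is not purified but acetylated at once (Ac2O, pyridine, DMAP cat.) to the hexacosaacetate F4, which is stable to air, can be chromatographed on silica and can be separated from under-cleaved material. Zemplén deacetylation (NaOMe cat., degassed MeOH, then acidic ion-exchange resin) should release the polyphenol, and the route is rejoined at 25.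

Step 15. Fluoride displacement on the octamer by the hindered 2,6-dimethoxyphenoxide may be too slow at a tolerable temperature, which would allow aryloxide exchange at the formyl-activated ether carbons to scramble the chain. The fallback sets out from 7. Silylation (Me3SiCl, Et3N, CH2Cl2) should give the trimethylsilyl ether F5. With 21 and CsF (cat.) in dry NMP at 80 °C, fluoride-catalysed desilylative etherification generates the unsolvated phenoxide only transiently, and loss of Me3SiF drives the coupling without carbonate base. The route is rejoined at 22.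

**Further compounds**

F1 | step 16 | decamer with 1-hydroxyethyl groups on C4 of rings C, E, G, I and J (mixture of diastereomers, configuration not assigned) | COc1cc(OC)c(Oc2cc(OC)c(Oc3cc(OC)c(C(C)O)c(OC)c3Oc3cc(OC)c(Oc4cc(OC)c(C(C)O)c(OC)c4Oc4cc(OC)c(Oc5cc(OC)c(C(C)O)c(OC)c5Oc5cc(OC)c(Oc6cc(OC)c(C(C)O)c(OC)c6Oc6cc(OC)c(C(C)O)c(OC)c6)c(OC)c5)c(OC)c4)c(OC)c3)c(OC)c2)c(OC)c1
F2 | step 16 | decamer with acetyl groups on C4 of rings C, E, G, I and J | COc1cc(OC)c(Oc2cc(OC)c(Oc3cc(OC)c(C(C)=O)c(OC)c3Oc3cc(OC)c(Oc4cc(OC)c(C(C)=O)c(OC)c4Oc4cc(OC)c(Oc5cc(OC)c(C(C)=O)c(OC)c5Oc5cc(OC)c(Oc6cc(OC)c(C(C)=O)c(OC)c6Oc6cc(OC)c(C(C)=O)c(OC)c6)c(OC)c5)c(OC)c4)c(OC)c3)c(OC)c2)c(OC)c1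
F3 | step 16 | decamer penta-acetate, acetoxy groups on C4 of rings C, E, G, I and J | COc1cc(OC)c(Oc2cc(OC)c(Oc3cc(OC)c(OC(C)=O)c(OC)c3Oc3cc(OC)c(Oc4cc(OC)c(OC(C)=O)c(OC)c4Oc4cc(OC)c(Oc5cc(OC)c(OC(C)=O)c(OC)c5Oc5cc(OC)c(Oc6cc(OC)c(OC(C)=O)c(OC)c6Oc6cc(OC)c(OC(C)=O)c(OC)c6)c(OC)c5)c(OC)c4)c(OC)c3)c(OC)c2)c(OC)c1
F4 | step 17 | hexacosaacetate of 25 (all twenty-six hydroxyls acetylated) | CC(=O)Oc1cc(OC(C)=O)c(Oc2cc(OC(C)=O)c(Oc3cc(OC(C)=O)c(OC(C)=O)c(OC(C)=O)c3Oc3cc(OC(C)=O)c(Oc4cc(OC(C)=O)c(OC(C)=O)c(OC(C)=O)c4Oc4cc(OC(C)=O)c(Oc5cc(OC(C)=O)c(OC(C)=O)c(OC(C)=O)c5Oc5cc(OC(C)=O)c(Oc6cc(OC(C)=O)c(OC(C)=O)c(OC(C)=O)c6Oc6cc(OC(C)=O)c(OC(C)=O)c(OC(C)=O)c6)c(OC(C)=O)c5)c(OC(C)=O)c4)c(OC(C)=O)c3)c(OC(C)=O)c2)c(OC(C)=O)c1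
F5 | step 15 | trimethylsilyl ether of 7, [2,6-dimethoxy-4-(2,4,6-trimethoxyphenoxy)phenoxy]trimethylsilane | COc1cc(OC)c(Oc2cc(OC)c(O[Si](C)(C)C)c(OC)c2)c(OC)c1
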